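The C2–C3 methylene–methylene bond of the ten-membered carbocycle is disconnected by a retro-oxy-Cope. The key step, an anionic oxy-Cope ring expansion of a shikimate-derived cis-1-vinyl-2-isopropenylcyclohexanol, breaks the C5–C10 bond of the cyclohexane (C5, C6, C7, C8, C9, C10) and forms C2–C3, closing the cyclodecadiene in one operation. It exploits the C10–C1–C2–C3–C4–C5 segment: the chair transition state gives the 4Z alkene (later the cis-4,5-epoxide) and a C10 enolate of defined geometry that, after triflation, methylation and syn-hydroboration, sets C10 (methyl) and C1 (oxygen). The precursor already carries the C6, C7 and C8 oxygens; the butenolide (C6, C7, C11, C12, C13) is annulated afterwards.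

Key step: step 7

Remark 1: germacrane labels are used for all atoms (ring C1–C10; C11 lactone α-carbon, C12 lactone carbonyl, C13 CH2O; C14 methyl on C10; C15 methyl on C4). Shikimate C1, C2, C3, C4, C5, C6 become C10, C5, C6, C7, C8, C9.
Remark 2: ethyl 2-(diethoxyphosphoryl)acrylate (21) and monoisopinocampheylborane, IpcBH2, derived from (+)-α-pinene, are assumed to be purchasable reagents.

Step 1
Reactants: 1 (−)-shikimic acid
Product: 3 methyl 3,4-O-isopropylideneshikimate, via methyl shikimate 2 (not isolated)
Conditions: MeOH, camphorsulfonic acid (cat.), reflux; then Me2C(OMe)2, rt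
Reagents that add atoms: methanol CO; 2,2-dimethoxypropane COC(C)(C)OC
Why: Fischer esterification followed by acid-catalysed acetalisation of the only cis-diol (O6/O7) as the five-membered acetonide, with no stereocentre touched.

Step 2
Reactants: 3 methyl 3,4-O-isopropylideneshikimate
Product: 4 methyl 5-epi-3,4-O-isopropylidene-5-O-(4-methoxyphenyl)shikimate
Conditions: 4-methoxyphenol, PPh3, DIAD, THF, 0 °C → rt
Reagents that add atoms: 4-methoxyphenol COc1ccc(O)cc1
Why: Mitsunobu etherification in which the phenol displaces the activated C8 hydroxyl with SN2 inversion, placing the C8 oxygen cis to the C6/C7 oxygens as in the target and installing an ether that is inert to the basic steps ahead.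

Step 3
Reactants: 4 methyl 5-epi-3,4-O-isopropylidene-5-O-(4-methoxyphenyl)shikimate
Product: 6 saturated methyl ester with isopropenyl on C5, via silyl ketene acetal 5 (not isolated)
Conditions: isopropenylMgBr, CuBr·SMe2 (cat.), Me3SiCl, THF, −78 → −40 °C; then aq. NH4Cl
Reagents that add atoms: isopropenylmagnesium bromide CC(=C)[Mg]Br
Why: copper-catalysed, silyl-chloride-accelerated conjugate addition of the alkenyl Grignard reagent to the enoate, in which the three ring oxygens shield one face so that isopropenyl enters C5 trans to the C6 oxygen; hydrolysis of ketene acetal 5 gives 6 as C10 epimers (C10 is set in step 4).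

Step 4
Reactants: 6 saturated methyl ester
Product: 8 α-hydroxy ester, via potassium enolate 7 (not isolated)
Conditions: KN(SiMe3)2, THF, −78 °C; then 2-(phenylsulfonyl)-3-phenyloxaziridine, −78 °C
Reagents that add atoms: 2-(phenylsulfonyl)-3-phenyloxaziridine O=S(=O)(c1ccccc1)N1OC1c1ccccc1
Why: enolate hydroxylation with an N-sulfonyloxaziridine (Davis oxidation), in which the bulky oxidant should attack the exocyclic enolate 7 along the equatorial trajectory anti to the vicinal isopropenyl group, so the new C10 hydroxyl is trans to isopropenyl and the ester (the future vinyl group) is cis to it.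

Step 5
Reactants: 8 α-hydroxy ester
Product: 9 α-hydroxy aldehyde
Conditions: i-Bu2AlH (2.2 equiv), CH2Cl2, −78 °C; Rochelle salt work-up
Reagents that add atoms: none
Why: partial ester reduction that should stop at the aldehyde because the neighbouring alkoxide holds the tetrahedral aluminate as a chelate until work-up; the quaternary C10 cannot epimerise.

Step 6
Reactants: 9 α-hydroxy aldehyde
Product: 10 cis-1-vinyl-2-isopropenylcyclohexanol
Conditions: Ph3PCH3Br, KN(SiMe3)2, THF, 0 °C → rt
Reagents that add atoms: methyltriphenylphosphonium bromide [Br-].C[P+](c1ccccc1)(c1ccccc1)c1ccccc1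
Why: Wittig methylenation of the non-enolisable aldehyde with excess ylide (the first equivalent deprotonates the hydroxyl) gives the vinyl group cis to isopropenyl without touching a stereocentre.

Step 7
Reactants: 10 cis-1-vinyl-2-isopropenylcyclohexanol
Product: 13 cyclodecadienyl triflate, via potassium alkoxide 11 (not isolated), via potassium dienolate 12 (not isolated)
Conditions: KH, 18-crown-6, THF, 0 °C → rt; then PhNTf2, −78 → 0 °C
Reagents that add atoms: N-phenylbis(trifluoromethanesulfonimide) O=S(=O)(N(c1ccccc1)S(=O)(=O)C(F)(F)F)C(F)(F)F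
Why: KH/18-crown-6 gives the naked alkoxide 11, which undergoes an alkoxide-accelerated [3,3]-sigmatropic (anionic oxy-Cope) rearrangement in which the C5–C10 σ-bond breaks while C2–C3 forms, and the resulting enolate 12 is O-sulfonylated by PhNTf2 before it can equilibrate. The closest known reaction type is the oxy-Cope ring expansion of 1,2-divinylcyclohexanols to cyclodec-5-enones with trapping of the enolate. The ten-membered ring is closed by a four-atom ring expansion of the cyclohexane through a six-centre chair transition state, not by an end-to-end cyclisation, so no high dilution is needed. No stereocentre is created and C6, C7, C8 are untouched; the two alkene geometries are set by the chair, in which C6 is axial (giving the 4Z alkene) and C9 is equatorial (giving the enolate with C9 trans to C2, later the 1(10)E alkene). The step needs the chair of the cis-dialkenyl isomer with equatorial isopropenyl and axial vinyl, not the ring-flipped chair or a boat; the all-cis C6/C7/C8 oxygens secure this because the flipped chair would carry three syn-axial oxygens. Enolate regiochemistry (C1, not C9) follows from the mechanism, and immediate triflation guards against β-elimination of the C8 aryloxide.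

Step 8
Reactants: 13 cyclodecadienyl triflate
Product: 14 (1(10)E,4Z)-diene
Conditions: MeMgBr, Fe(acac)3 (cat.), THF/NMP, −30 °C
Reagents that add atoms: methylmagnesium bromide C[Mg]Br
Why: iron-catalysed alkyl–alkenyl cross-coupling of the enol triflate with the methyl Grignard reagent (Kumada type) proceeds with retention of alkene geometry and puts C14 on C10, giving the 1(10)E trisubstituted alkene.

Step 9
Reactants: 14 (1(10)E,4Z)-diene
Product: 16 (1S,10R)-alcohol, via alkylborane 15 (not isolated)
Conditions: IpcBH2 [from (+)-α-pinene], THF, −25 °C; then NaOH, H2O2, 0 °C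
Reagents that add atoms: hydrogen peroxide OO
Why: asymmetric hydroboration–oxidation with an isopinocampheylborane, which should attack only the unhindered 1(10)E alkene (the 4Z alkene is shielded and deactivated by the allylic acetonide oxygen) with boron at C1; syn addition across the E alkene from the outer face of the conformer delivered by the chair transition state, the face this reagent also prefers for E-trisubstituted alkenes, should set 1S (OH) and 10R (H) together, and oxidation retains configuration.

Step 10
Reactants: 16 (1S,10R)-alcohol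
Product: 17 C1 acetate
Conditions: Ac2O, pyridine, DMAP (cat.), CH2Cl2, rt
Reagents that add atoms: acetic anhydride CC(=O)OC(C)=O
Why: DMAP-catalysed acylation of the only free hydroxyl installs the C1 acetate of the target with retention.

Step 11
Reactants: 17 C1 acetate
Product: 18 C8 alcohol
Conditions: (NH4)2Ce(NO3)6, MeCN/H2O (4:1), 0 °C, short reaction time
Reagents that add atoms: none
Why: oxidative dearylation in which tetravalent cerium oxidises the electron-rich 4-methoxyphenyl ether to a quinone-type cation that is hydrolysed to benzoquinone and the free C8 alcohol with retention (the C8–O bond is not broken), a brief reaction at 0 °C that should spare acetonide, acetate and the trisubstituted alkene.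

Step 12
Reactants: 18 C8 alcohol
Product: 19 C8 tiglate
Conditions: tigloyl chloride, Et3N, DMAP (cat.), CH2Cl2, 0 °C → rt
Reagents that add atoms: tigloyl chloride C/C=C(\C)C(Cl)=O
Why: DMAP-catalysed acylation of the single free hydroxyl with retention at C8; the E enoate is the stable isomer and should not isomerise.

Step 13
Reactants: 19 C8 tiglate
Product: 20 cis-6,7-diol
Conditions: AcOH/H2O (4:1), 45 °C
Reagents that add atoms: none
Why: acid-catalysed hydrolysis of the isopropylidene acetal liberates the 6,7-diol, while the two esters and the allylic C6–O bond should survive dilute acetic acid.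

Step 14
Reactants: 21 ethyl 2-(diethoxyphosphoryl)acrylate; 22 4-methoxybenzyl alcohol
Product: 23 ethyl 2-(diethoxyphosphoryl)-3-[(4-methoxybenzyl)oxy]propanoate
Conditions: KOt-Bu (cat.), THF, 0 °C
Reagents that add atoms: none
Why: base-catalysed oxa-Michael addition of the benzylic alkoxide to the doubly activated vinylphosphonate gives the racemic β-alkoxy phosphonate, whose stereocentre is destroyed in step 19.

Step 15
Reactants: 23 ethyl 2-(diethoxyphosphoryl)-3-[(4-methoxybenzyl)oxy]propanoate
Product: 24 2-(diethoxyphosphoryl)-3-[(4-methoxybenzyl)oxy]propanoic acid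
Conditions: LiOH·H2O (1.05 equiv), THF/H2O, 0 °C; then aq. HCl to pH 3
Reagents that add atoms: lithium hydroxide [Li+].[OH-]
Why: saponification of the carboxylic ester at 0 °C with one equivalent of hydroxide, the phosphonate diester being much slower to hydrolyse, gives the acid after acidification.

Step 16
Reactants: 20 cis-6,7-diol; 24 2-(diethoxyphosphoryl)-3-[(4-methoxybenzyl)oxy]propanoic acid
Product: 25 C6 phosphonoacyl ester with free C7 hydroxyl
Conditions: EDC, DMAP (cat.), CH2Cl2, −20 → 0 °C
Reagents that add atoms: none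
Why: carbodiimide (Steglich-type) esterification in which the allylic C6 hydroxyl, with an sp2 neighbour, should be acylated in preference to the C7 hydroxyl, which is flanked by two oxygenated carbons and is the least reactive position of shikimate-type triols; no stereocentre changes.

Step 17
Reactants: 25 C6 phosphonoacyl ester
Product: 26 (4R,5S)-epoxide
Conditions: VO(acac)2 (cat.), t-BuOOH, CH2Cl2, 0 °C → rt
Reagents that add atoms: tert-butyl hydroperoxide CC(C)(C)OO
Why: vanadium-catalysed hydroxyl-directed epoxidation in which, with O6 acylated, only the homoallylic C7 hydroxyl binds the metal; allylic 1,3-strain of the Z alkene holds H6 in the alkene plane, so the vanadate on O7 should deliver oxygen to the face anti to the C6 acyloxy group and give the cis-4,5-epoxide as 4R,5S, while the electron-poor tiglate is inert.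

Step 18
Reactants: 26 (4R,5S)-epoxide
Product: 27 C7 ketone
Conditions: Dess–Martin periodinane, pyridine, CH2Cl2, 0 °C → rt
Reagents that add atoms: none
Why: Dess–Martin oxidation of the secondary C7 alcohol under pyridine buffering gives the α-acyloxy ketone without affecting the epoxide or the neighbouring stereocentres.

Step 19
Reactants: 27 C7 ketone
Product: 28 butenolide with C13 4-methoxybenzyl ether
Conditions: LiCl, i-Pr2NEt, MeCN, 0 °C → rt
Reagents that add atoms: none
Why: intramolecular Horner–Wadsworth–Emmons olefination (LiCl/amine variant) in which only the phosphonate C–H is acidic enough for the mild base, and five-membered ring closure onto the activated α-oxygenated ketone should form the tetrasubstituted C7=C11 butenolide faster than epimerisation at C6/C8 or base-induced epoxide opening.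

Step 20
Reactants: 28 butenolide with C13 4-methoxybenzyl ether
Product: 29 C13 alcohol
Conditions: DDQ, CH2Cl2/pH 7 buffer, 0 °C → rt
Reagents that add atoms: none
Why: oxidative cleavage of the 4-methoxybenzyl ether by DDQ (hydride abstraction, then hydrolysis of the oxocarbenium ion) frees the primary C13 alcohol and should spare epoxide, esters and the electron-poor alkenes.

Step 21
Reactants: 29 C13 alcohol
Product: 30 target CNP0287840.1
Conditions: Ac2O, pyridine, CH2Cl2, 0 °C
Reagents that add atoms: acetic anhydride CC(=O)OC(C)=O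
Why: acetylation of the primary allylic alcohol under weakly basic conditions (no γ-deprotonation of the butenolide next to the epoxide) completes the target.

Compound list
1 | (−)-shikimic acid, (3R,4S,5R)-3,4,5-trihydroxycyclohex-1-ene-1-carboxylic acid | OC(=O)C1=C[C@@H](O)[C@@H](O)[C@H](O)C1 | starting material
2 | methyl shikimate | COC(=O)C1=C[C@@H](O)[C@@H](O)[C@H](O)C1 | intermediate (not isolated)
3 | methyl 3,4-O-isopropylideneshikimate (free 5-OH trans to the acetonide oxygens) | COC(=O)C1=C[C@H]2OC(C)(C)O[C@H]2[C@H](O)C1 | intermediate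
4 | methyl (3R,4S,5S)-3,4-O-isopropylidene-5-(4-methoxyphenoxy)cyclohex-1-ene-1-carboxylate (three ring oxygens all cis) | COC(=O)C1=C[C@H]2OC(C)(C)O[C@H]2[C@@H](Oc3ccc(OC)cc3)C1 | intermediate
5 | methyl trimethylsilyl ketene acetal of 6 (exocyclic C=C at C10) | COC(O[Si](C)(C)C)=C1[C@H](C(C)=C)[C@H]2OC(C)(C)O[C@H]2[C@@H](Oc3ccc(OC)cc3)C1 | intermediate (not isolated)
6 | methyl 2-isopropenyl-3,4-O-isopropylidene-5-(4-methoxyphenoxy)cyclohexane-1-carboxylate (isopropenyl trans to the adjacent acetonide oxygen; epimers at the ester carbon) | COC(=O)C1[C@H](C(C)=C)[C@H]2OC(C)(C)O[C@H]2[C@@H](Oc3ccc(OC)cc3)C1 | intermediate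
7 | potassium ester enolate of 6 | COC([O-])=C1[C@H](C(C)=C)[C@H]2OC(C)(C)O[C@H]2[C@@H](Oc3ccc(OC)cc3)C1.[K+] | intermediate (not isolated)
8 | methyl (1R)-1-hydroxy-2-isopropenyl-3,4-O-isopropylidene-5-(4-methoxyphenoxy)cyclohexane-1-carboxylate (OH cis to the three ring oxygens, trans to isopropenyl) | COC(=O)[C@]1(O)[C@H](C(C)=C)[C@H]2OC(C)(C)O[C@H]2[C@@H](Oc3ccc(OC)cc3)C1 | intermediate
9 | 1-hydroxy-2-isopropenyl-3,4-O-isopropylidene-5-(4-methoxyphenoxy)cyclohexane-1-carbaldehyde (same configuration as 8) | O=C[C@]1(O)[C@H](C(C)=C)[C@H]2OC(C)(C)O[C@H]2[C@@H](Oc3ccc(OC)cc3)C1 | intermediate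
10 | 1-vinyl-2-isopropenyl-3,4-O-isopropylidene-5-(4-methoxyphenoxy)cyclohexan-1-ol (vinyl cis to isopropenyl; OH and the three ring oxygens on the opposite face) | C=C[C@]1(O)[C@H](C(C)=C)[C@H]2OC(C)(C)O[C@H]2[C@@H](Oc3ccc(OC)cc3)C1 | intermediate
11 | potassium alkoxide of 10 | C=C[C@]1([O-])[C@H](C(C)=C)[C@H]2OC(C)(C)O[C@H]2[C@@H](Oc3ccc(OC)cc3)C1.[K+] | intermediate (not isolated)
12 | potassium dienolate: ten-membered ring, C10(O−)=C1 with C9 trans to C2, C4(Me)=C5 Z, 6,7-O-isopropylidene, 8-O-(4-methoxyphenyl) | [O-]/C1=C\CC/C(C)=C\[C@H]2OC(C)(C)O[C@H]2[C@@H](Oc3ccc(OC)cc3)C1.[K+] | intermediate (not isolated)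
13 | enol triflate of 12 (C10–OTf, C9 trans to C2; 4Z) | O=S(=O)(O/C1=C\CC/C(C)=C\[C@H]2OC(C)(C)O[C@H]2[C@@H](Oc3ccc(OC)cc3)C1)C(F)(F)F | intermediate
14 | (1(10)E,4Z)-6,7-(isopropylidenedioxy)-8-(4-methoxyphenoxy)germacra-1(10),4-diene (C6, C7, C8 oxygens all cis) | C/C1=C\CC/C(C)=C\[C@H]2OC(C)(C)O[C@H]2[C@@H](Oc3ccc(OC)cc3)C1 | intermediate
15 | C1 (isopinocampheyl)borane adduct of 14 (B on C1, H on C10, syn) | C[C@H]1[C@@H](B[C@@H]4C[C@@H]5C[C@H]([C@H]4C)C5(C)C)CC/C(C)=C\[C@H]2OC(C)(C)O[C@H]2[C@@H](Oc3ccc(OC)cc3)C1 | intermediate (not isolated)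
16 | (1S,10R,4Z)-6,7-(isopropylidenedioxy)-8-(4-methoxyphenoxy)germacr-4-en-1-ol | C[C@H]1[C@@H](O)CC/C(C)=C\[C@H]2OC(C)(C)O[C@H]2[C@@H](Oc3ccc(OC)cc3)C1 | intermediate
17 | C1 acetate of 16 | C[C@H]1[C@@H](OC(C)=O)CC/C(C)=C\[C@H]2OC(C)(C)O[C@H]2[C@@H](Oc3ccc(OC)cc3)C1 | intermediate
18 | (4Z)-1-acetoxy-6,7-(isopropylidenedioxy)germacr-4-en-8-ol | C[C@H]1[C@@H](OC(C)=O)CC/C(C)=C\[C@H]2OC(C)(C)O[C@H]2[C@@H](O)C1 | intermediate
19 | C8 tiglate [(E)-2-methylbut-2-enoate] of 18 | C[C@H]1[C@@H](OC(C)=O)CC/C(C)=C\[C@H]2OC(C)(C)O[C@H]2[C@@H](OC(=O)/C(C)=C/C)C1 | intermediate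
20 | (4Z)-1-acetoxy-8-tigloyloxygermacr-4-ene-6,7-diol (cis-diol) | C[C@H]1[C@@H](OC(C)=O)CC/C(C)=C\[C@@H](O)[C@@H](O)[C@@H](OC(=O)/C(C)=C/C)C1 | intermediate
21 | ethyl 2-(diethoxyphosphoryl)acrylate | C=C(C(=O)OCC)P(=O)(OCC)OCC | starting material
22 | 4-methoxybenzyl alcohol | COc1ccc(CO)cc1 | starting material
23 | ethyl 2-(diethoxyphosphoryl)-3-[(4-methoxybenzyl)oxy]propanoate (racemic) | CCOC(=O)C(COCc1ccc(OC)cc1)P(=O)(OCC)OCC | intermediate
24 | 2-(diethoxyphosphoryl)-3-[(4-methoxybenzyl)oxy]propanoic acid (racemic) | OC(=O)C(COCc1ccc(OC)cc1)P(=O)(OCC)OCC | intermediate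
25 | 20 esterified at O6 with acid 24, C7–OH free (epimers at the phosphonate carbon) | C[C@H]1[C@@H](OC(C)=O)CC/C(C)=C\[C@@H](OC(=O)C(COCc3ccc(OC)cc3)P(=O)(OCC)OCC)[C@@H](O)[C@@H](OC(=O)/C(C)=C/C)C1 | intermediate
26 | (4R,5S)-4,5-epoxide of 25 (cis-epoxide, oxygen anti to the C6 acyloxy group) | C[C@H]1[C@@H](OC(C)=O)CC[C@@]2(C)O[C@H]2[C@@H](OC(=O)C(COCc3ccc(OC)cc3)P(=O)(OCC)OCC)[C@@H](O)[C@@H](OC(=O)/C(C)=C/C)C1 | intermediate
27 | C7 ketone of 26 | C[C@H]1[C@@H](OC(C)=O)CC[C@@]2(C)O[C@H]2[C@@H](OC(=O)C(COCc3ccc(OC)cc3)P(=O)(OCC)OCC)C(=O)[C@@H](OC(=O)/C(C)=C/C)C1 | intermediate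
28 | 13-O-(4-methoxybenzyl) ether of 29: 7(11)-en-6,12-olide with 4,5-epoxide, 1-OAc, 8-OTig | C[C@H]1[C@@H](OC(C)=O)CC[C@@]2(C)O[C@H]2[C@H]2OC(=O)C(COCc3ccc(OC)cc3)=C2[C@@H](OC(=O)/C(C)=C/C)C1 | intermediate
29 | 13-deacetyl target (free C13–OH) | C[C@H]1[C@@H](OC(C)=O)CC[C@@]2(C)O[C@H]2[C@H]2OC(=O)C(CO)=C2[C@@H](OC(=O)/C(C)=C/C)C1 | intermediate
30 | CNP0287840.1: (1S,4R,5S,6S,8S,10R)-1,13-diacetoxy-4,5-epoxy-8-tigloyloxygermacr-7(11)-en-6,12-olide | C/C=C(\C)C(=O)O[C@H]1C[C@@H](C)[C@@H](OC(C)=O)CC[C@@]2(C)O[C@H]2[C@H]2OC(=O)C(COC(C)=O)=C12 | target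

Total step count: 21 steps. Longest linear sequence: 19 steps (steps 1–13 and 16–21; steps 14–15 are the side branch to acid 24).

Steps most likely to fail

Step 7 (key step). What may go wrong: proton transfer within the dienolate 12 (C1 to C9) before O-sulfonylation, followed by β-elimination of the C8 aryloxide; incomplete O-triflation of the potassium enolate; or leakage through the ring-flipped chair, which would erode the 4Z geometry. Fallback, setting out from 10 and coming back at 13: the rearrangement is run as before, but the enolate is quenched at −78 °C with Me3SiCl/Et3N to give the trimethylsilyl enol ether F1, a neutral and isolable carrier of the enolate regiochemistry and geometry. MeLi (THF, 0 °C) then liberates the lithium enolate from F1, which is O-sulfonylated with N-(5-chloro-2-pyridyl)bis(trifluoromethanesulfonimide) to give 13.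

Step 16. What may go wrong: acylation at O7 or at both hydroxyls, and DMAP-promoted acyl migration between the cis-vicinal oxygens (including tigloyl migration from O8 to O7). Fallback, setting out from 20 and coming back at 25: the diol is converted into the cyclic dibutylstannylene acetal F2 (Bu2SnO, toluene, reflux with removal of water). F2 is acylated at −20 °C with the acid chloride F3, made from 24 with oxalyl chloride and DMF (cat.). The tin acetal activates a single oxygen, expected to be the less hindered allylic O6, and stops after one acylation, giving 25 without an amine catalyst.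

Step 17. What may go wrong: sluggish or undirected epoxidation of the hindered, inductively deactivated Z alkene; oxygen delivery to the other face if the ring does not allow the conformer with H6 in the alkene plane; or Lewis-acid-promoted opening of the new epoxide by the free C7 hydroxyl. Fallback, setting out from 25 and coming back at 30, with the epoxide postponed to the end:
- Dess–Martin oxidation of 25 gives the ketone F4.
- LiCl/i-Pr2NEt closes the butenolide F5.
- DDQ frees the C13 alcohol F6.
- Ac2O/pyridine gives the 4,5-alkene analogue of the target, F7.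
- N-bromosuccinimide in aqueous THF converts F7 into the bromohydrin F8: the bromonium ion forms on the exposed face on the lactone-oxygen side and water opens it at the tertiary C4 from the other face.
- Ag2O closes the epoxide with inversion at C5, placing the oxygen on the face opposite to electrophilic attack and giving 30.

Further compounds
F1 | step 7 | trimethylsilyl enol ether of the oxy-Cope product (C10–OSiMe3, C9 trans to C2; 4Z; 6,7-O-isopropylidene; 8-O-(4-methoxyphenyl)) | C[Si](C)(C)O/C1=C\CC/C(C)=C\[C@H]2OC(C)(C)O[C@H]2[C@@H](Oc3ccc(OC)cc3)C1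
F2 | step 16 | 6,7-O-dibutylstannylene acetal of 20 | C[C@H]1[C@@H](OC(C)=O)CC/C(C)=C\[C@H]2O[Sn](CCCC)(CCCC)O[C@H]2[C@@H](OC(=O)/C(C)=C/C)C1
F3 | step 16 | 2-(diethoxyphosphoryl)-3-[(4-methoxybenzyl)oxy]propanoyl chloride | O=C(Cl)C(COCc1ccc(OC)cc1)P(=O)(OCC)OCC
F4 | step 17 | C7 ketone of 25 (4Z alkene retained) | C[C@H]1[C@@H](OC(C)=O)CC/C(C)=C\[C@@H](OC(=O)C(COCc3ccc(OC)cc3)P(=O)(OCC)OCC)C(=O)[C@@H](OC(=O)/C(C)=C/C)C1
F5 | step 17 | (4Z)-1-acetoxy-13-(4-methoxybenzyloxy)-8-tigloyloxygermacra-4,7(11)-dien-6,12-olide | C[C@H]1[C@@H](OC(C)=O)CC/C(C)=C\[C@H]2OC(=O)C(COCc3ccc(OC)cc3)=C2[C@@H](OC(=O)/C(C)=C/C)C1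
F6 | step 17 | (4Z)-1-acetoxy-13-hydroxy-8-tigloyloxygermacra-4,7(11)-dien-6,12-olide | C[C@H]1[C@@H](OC(C)=O)CC/C(C)=C\[C@H]2OC(=O)C(CO)=C2[C@@H](OC(=O)/C(C)=C/C)C1
F7 | step 17 | (4Z)-1,13-diacetoxy-8-tigloyloxygermacra-4,7(11)-dien-6,12-olide (4,5-alkene analogue of 30) | C[C@H]1[C@@H](OC(C)=O)CC/C(C)=C\[C@H]2OC(=O)C(COC(C)=O)=C2[C@@H](OC(=O)/C(C)=C/C)C1
F8 | step 17 | bromohydrin of F7: 4-hydroxy (configuration of the final C4–O bond), 5-bromo (opposite face) | C[C@H]1[C@@H](OC(C)=O)CC[C@@](C)(O)[C@H](Br)[C@H]2OC(=O)C(COC(C)=O)=C2[C@@H](OC(=O)/C(C)=C/C)C1
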